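## Structural features

Mururin C (15) is a 2-arylbenzofuran: the benzo ring A and the furan ring C share the C3a–C7a bond, and the trioxygenated phenyl ring B is attached through the C2–C1' bond. Ring C is fully substituted and carries a formyl group on C3. Ring A carries a methoxyl on C7 and a 3-hydroxypropyl chain on C5, leaving C4 and C6 as its only C–H positions, and ring B has hydroxyls on C3' and C4' and a methoxyl on C5'. The target has no stereocentre, so no stereocentres stand next to each other; the only one met on the way is C2 of a 2,3-dihydrobenzofuran, which is erased on aromatisation and can be carried as a racemate. The fragile groups are the free catechol of ring B (oxidised by air, above all in base), the C3 aldehyde (a vinylogous formate that does not tolerate reducing conditions) and, less so, the primary alcohol. The real difficulty is regiocontrol: ring B must sit on C2 and a one-carbon unit on C3, ring A needs four different substituents in a 1,2,3,5 pattern, and the catechol must be freed at the end without harming the aldehyde or either methyl ether. The key step uses the fact that C7a has two unlike neighbours in ring A, C7 with its methoxyl and C3a with a hydrogen, so an iodide on C7a has one ortho position blocked and one open. That is the pattern a palladium/norbornene relay needs to alkylate once at C3a and then close a C–O bond at C7a.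

## Logic of the disconnections

15 ⇒ 14. The three O–CH2Ph bonds (two on the ring B catechol, one on the side-chain oxygen) are cut last. The catechol and the alcohol therefore stay masked through the oxidation and formylation steps, and one operation frees all three. The forward step must remove benzyl groups without reducing the aldehyde or the C2=C3 bond and without cleaving a methyl ether.

14 ⇒ 12 (through 13). The C3–CHO bond is cut because C3 of a 2-arylbenzofuran is its most nucleophilic carbon. This removes the only substituent that is not part of the ring system. The forward step must formylate C3 in preference to C4, C6 and the ring B positions, and the side-chain oxygen must be protected against the formylating agent.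

12 ⇒ 11. The C2=C3 double bond is taken back to a single bond with hydrogen on C2 and C3. The dihydrobenzofuran is what the annulation delivers, and its C2 stereocentre has no bearing on the target. The forward step must dehydrogenate the C2–C3 bond without oxidising the other benzylic positions.

11 ⇒ 7 + 10. The C3–C3a and C7a–O1 bonds are cut together. This splits the skeleton into two pieces of similar size: ring A as a simple iodoanisole with the chain in place, and ring B with C2, C3 and O1 as an epoxide. The forward step must alkylate only once at C3a, open the epoxide at its CH2 carbon, and end with C–O bond formation at C7a.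

10 ⇒ 9 ⇒ 8. The epoxide C3–C2 and C3–O bonds are cut (methylene transfer to an aldehyde), then the two phenolic O–benzyl bonds. This leads to a commercial benzaldehyde that already has the ring B oxygen pattern. The forward steps are routine, but the electron-rich epoxide must be handled without acid.

7 ⇒ 5 (through 6). The C–I bond is traced to a C–N bond. An amino group on the future C7a marks the position for iodine with no regiochemical question. The forward step is a diazotisation–iodination that must spare the benzyl ether.

5 ⇒ 1 + 2 + 3 (through 4). The aryl–CH2 bond of the chain is cut. The whole three-carbon chain with its protected oxygen then comes from an allyl ether by hydroboration and cross-coupling onto a commercial bromoaniline. This gives 7 in two steps and avoids any alkene or ester reduction next to a C–I bond, which a chain extension from a 4-iodobenzoate would need.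

## Other disconnections considered

Alternative 1: Danheiser benzannulation that builds ring A onto a finished furan.
- **Cut:** C4–C5, C6–C7 and C7–C7a.
- **Forward step:** the furyl diazoketone ethyl 4-(2-diazoacetyl)-2-(3,4-dibenzyloxy-5-methoxyphenyl)furan-3-carboxylate A1 is irradiated with (triisopropylsiloxy)acetylene A2 and then heated. Wolff rearrangement, [2+2] cycloaddition, four-electron ring opening, six-electron closure onto the furan carbon next to oxygen and tautomerisation should give ethyl 2-(3,4-dibenzyloxy-5-methoxyphenyl)-7-hydroxy-5-(triisopropylsilyloxy)benzofuran-3-carboxylate A3.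
- **In favour:** the ring A oxygen pattern is fixed by the mechanism. The C3 carbon is present from the start, so no formylation selectivity arises, which is better than the chosen plan. The aromatic benzofuran forms directly, so no dehydrogenation is needed, which is also better. No transition metal is involved.
- **Against:** the alkyne carbon that becomes C5 delivers oxygen, whereas the target needs carbon there. After A3 the route would need methylation at C7, desilylation, triflation, a cross-coupling for the chain, a two-step ester-to-aldehyde adjustment and debenzylation. A1 itself, a furan with an ester and a diazoacetyl group on adjacent carbons, needs a linear build of several steps and the handling of a diazoketone under photolysis.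
- **Comparison:** on structure it is superior at C3 and mismatched at C5. On mechanism it is a well-ordered pericyclic cascade against a catalytic relay with more competing paths. On step economy it is clearly inferior, at well over twelve steps against eight.

Alternative 2: a geminal dibromoalkene as a twofold electrophilic C2.
- **Cut:** O1–C2 and C2–C1'.
- **Forward step:** methyl 3,3-dibromo-2-[2-hydroxy-3-methoxy-5-(3-(tert-butyldimethylsilyloxy)propyl)phenyl]acrylate A4 and the ring B boronate 2-(3,4-dibenzyloxy-5-methoxyphenyl)-4,4,5,5-tetramethyl-1,3,2-dioxaborolane A5 are combined with Pd(OAc)2, SPhos and K3PO4. The phenoxide replaces one bromine to close the furan, and the remaining C2–Br bond is coupled to give methyl 2-(3,4-dibenzyloxy-5-methoxyphenyl)-7-methoxy-5-(3-(tert-butyldimethylsilyloxy)propyl)benzofuran-3-carboxylate A6.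
- **In favour:** it is as convergent as the chosen plan, which is an equal point. Ring B arrives as a boronate, which is sturdier than an electron-rich aryl epoxide, a better point. The C3 carbon is built in and the aromatic oxidation level is reached directly, two further better points. Both events of the key step are well-understood coupling chemistry, so the key step is probably the less risky of the two.
- **Against:** A4 is costly. It needs ortho C-acylation of a ring A phenol with an oxalyl unit, dibromo-olefination of the hindered keto ester and protecting-group traffic on the phenol, about five or six steps against two for 7. After A6 the ester must be reduced and re-oxidised and two kinds of protecting group removed, four operations against three.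
- **Comparison:** on structure it solves C3 better. On mechanism it is more conservative. On step economy it is worse, with a longest sequence of about ten steps against six.

Alternative 3: one-carbon insertion of a diazoacetate into a 2-hydroxybenzophenone.
- **Cut:** C2–C3, C3–C3a and O1–C2.
- **Forward step:** (5-allyl-2-hydroxy-3-methoxyphenyl)(3,4-dibenzyloxy-5-methoxyphenyl)methanone A7 is treated with ethyl diazoacetate A8 and HBF4·OEt2. Addition to the ketone, shift of ring A from C2 to C3 with loss of dinitrogen and condensation of the phenol on the new ketone would give ethyl 5-allyl-2-(3,4-dibenzyloxy-5-methoxyphenyl)-7-methoxybenzofuran-3-carboxylate A9.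
- **In favour:** A7 should be reachable by plain acylation chemistry. No transition metal is needed. C3 arrives with its carbon, and the benzofuran forms at the right oxidation level, two better points. The overall step count, about eight or nine, is roughly equal to that of the chosen plan.
- **Against:** diaryl ketones add diazoacetates much more slowly than the aldehydes on which this chemistry is most secure. The product depends on which aryl group migrates, and both rings are electron-rich; migration of ring B would lead to an isomeric keto ester that cannot close to the required benzofuran. The strong acid meets benzyl ethers and an allyl group that can isomerise. After A9 the allyl group must be hydroborated and the ester reduced and selectively re-oxidised beside a second primary alcohol.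
- **Comparison:** on structure it is equal or better at C3. On mechanism its selectivity rests on a migratory preference that the substrate does not clearly bias, whereas the chosen plan has a blocked ortho position. On step economy it is about equal.

Key step: step 5

Remark on the chemistry: the target has no stereocentre, so epoxide 10 and annulation product 11 are carried as racemates (one enantiomer drawn). 9-Borabicyclo[3.3.1]nonane is counted as reactant 2 because its boron atom is held by intermediate 4.

## Route

Step 1
Reactants: 1 allyl benzyl ether; 2 9-borabicyclo[3.3.1]nonane (9-BBN); 3 4-bromo-2-methoxyaniline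
Product: 5 4-(3-benzyloxypropyl)-2-methoxyaniline, via 9-(3-benzyloxypropyl)-9-borabicyclo[3.3.1]nonane 4 (not isolated)
Conditions: 1 + 2, THF, 0 °C to rt; then 3, Pd(dppf)Cl2 (5 mol %), aq K3PO4, THF/DMF, 65 °C
Reagents that add atoms: none
Why: 9-BBN adds to the terminal alkene of 1 with anti-Markovnikov selectivity to give the primary alkylborane 4, which after activation by aqueous phosphate transfers its alkyl group to the arylpalladium bromide formed from 3 (B-alkyl Suzuki–Miyaura coupling); the free aniline and the benzyl ether are inert here, and the amino group marks the carbon that will carry iodine.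

Step 2
Reactants: 5 4-(3-benzyloxypropyl)-2-methoxyaniline
Product: 7 4-(3-benzyloxypropyl)-1-iodo-2-methoxybenzene, via 4-(3-benzyloxypropyl)-2-methoxybenzenediazonium tosylate 6 (not isolated)
Conditions: p-TsOH·H2O, NaNO2, KI, MeCN/H2O, 10 °C to rt
Reagents that add atoms: potassium iodide, [K+].[I-] (iodine of 7); sodium nitrite, [Na+].[O-]N=O (second nitrogen of intermediate 6 only); p-toluenesulfonic acid, Cc1ccc(S(=O)(=O)O)cc1 (counter-ion of intermediate 6 only)
Why: Diazotisation to the arenediazonium tosylate 6 and displacement of dinitrogen by iodide (Sandmeyer-type iodination, no copper needed) places iodine exactly on the former amino carbon, ortho to the methoxyl and para to the chain; the alkyl benzyl ether is stable to aqueous sulfonic acid at room temperature.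

Step 3
Reactants: 8 3,4-dihydroxy-5-methoxybenzaldehyde
Product: 9 3,4-dibenzyloxy-5-methoxybenzaldehyde
Conditions: BnBr, K2CO3, DMF, 60 °C
Reagents that add atoms: benzyl bromide, BrCc1ccccc1
Why: Twofold Williamson etherification of the catechol; K2CO3 deprotonates only the phenols and the aldehyde is not touched.

Step 4
Reactants: 9 3,4-dibenzyloxy-5-methoxybenzaldehyde
Product: 10 rac-2-(3,4-dibenzyloxy-5-methoxyphenyl)oxirane (racemate; S enantiomer drawn)
Conditions: Me3S+ I−, KOt-Bu, DMSO/THF, 0 °C to rt
Reagents that add atoms: trimethylsulfonium iodide, C[S+](C)C.[I-]
Why: Corey–Chaykovsky epoxidation: dimethylsulfonium methylide adds to the aldehyde and the betaine closes with loss of dimethyl sulfide; the new stereocentre forms without control, which is intended because the racemate suffices. The electron-rich epoxide is acid-labile and should be used crude or after filtration through triethylamine-deactivated silica.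

Step 5
Reactants: 7 4-(3-benzyloxypropyl)-1-iodo-2-methoxybenzene; 10 rac-2-(3,4-dibenzyloxy-5-methoxyphenyl)oxirane
Product: 11 rac-2-(3,4-dibenzyloxy-5-methoxyphenyl)-5-(3-benzyloxypropyl)-7-methoxy-2,3-dihydrobenzofuran (racemate; R enantiomer drawn)
Conditions: Pd(OAc)2 (5 mol %), XPhos (10 mol %), potassium 5-norbornene-2-carboxylate (50 mol %), K2CO3, NMP, 70 °C, argon; 10 in excess
Reagents that add atoms: none
Why: Zerovalent palladium (from Pd(OAc)2 and XPhos) inserts into the C7a–I bond of 7, the norbornene inserts into the aryl–palladium bond, and carbonate-assisted palladation of the C3a–H bond gives the five-membered aryl–norbornyl palladacycle of divalent palladium. This electron-rich palladacycle opens epoxide 10 by SN2-type oxidative addition at the unsubstituted CH2 carbon to give a tetravalent palladium alkoxide, and reductive elimination forms the C3–C3a bond. Because both ortho positions of C7a are then occupied (methoxyl on C7, the new CH2 on C3a), the norbornene is expelled by β-carbon elimination, leaving an arylpalladium species of divalent palladium with the alkoxide tethered two carbons away. Ring C is closed by intramolecular C(sp2)–O reductive elimination from the six-membered aryl(alkoxo)palladium chelate, a Buchwald–Hartwig-type etherification that forms C7a–O1 and returns zerovalent palladium. The closest known reaction type is the palladium/norbornene (Catellani) annulation of ortho-substituted aryl iodides with epoxides to 2,3-dihydrobenzofurans. No stereocentre is created: C2 is the epoxide carbon that is not attacked, so its configuration is carried over, and the racemate is used because C2 becomes planar in step 6. The selectivities needed are single alkylation at C3a, secured by the C7 methoxyl that blocks the second ortho position, and attack at the epoxide CH2 and not at the benzylic carbon, secured by the steric demand of the palladacycle. The bulky biarylphosphine is chosen to favour C–O reductive elimination over β-hydride elimination of the alkoxide, and the moderate temperature and the excess of 10 limit losses by epoxide isomerisation.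

Step 6
Reactants: 11 rac-2-(3,4-dibenzyloxy-5-methoxyphenyl)-5-(3-benzyloxypropyl)-7-methoxy-2,3-dihydrobenzofuran
Product: 12 2-(3,4-dibenzyloxy-5-methoxyphenyl)-5-(3-benzyloxypropyl)-7-methoxybenzofuran
Conditions: DDQ, 1,4-dioxane, 90 °C
Reagents that add atoms: none
Why: Quinone dehydrogenation: DDQ abstracts hydride from C2, which is benzylic to ring B and α to O1, and loss of a C3 proton from the oxocarbenium ion gives the aromatic furan, a standard conversion of 2-aryl-2,3-dihydrobenzofurans into 2-arylbenzofurans. Plain benzyl ethers are oxidised far more slowly than this doubly activated C–H bond, and the C2 stereocentre disappears here.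

Step 7
Reactants: 12 2-(3,4-dibenzyloxy-5-methoxyphenyl)-5-(3-benzyloxypropyl)-7-methoxybenzofuran
Product: 14 2-(3,4-dibenzyloxy-5-methoxyphenyl)-5-(3-benzyloxypropyl)-7-methoxybenzofuran-3-carbaldehyde, via 3-(dimethyliminiomethyl)benzofuran chloride 13 (not isolated)
Conditions: POCl3, DMF, 0 to 70 °C; then H2O, 50 °C (neutralised with aq NaHCO3 on work-up)
Reagents that add atoms: N,N-dimethylformamide, CN(C)C=O (formyl carbon; also the dimethylamino group of intermediate 13); water, O (formyl oxygen); phosphoryl chloride, O=P(Cl)(Cl)Cl (chloride counter-ion of intermediate 13 only)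
Why: Vilsmeier–Haack formylation: C3 is the β-carbon of an aryl enol ether conjugated with the electron-rich ring B and is the most nucleophilic carbon of 12, so the chloroiminium ion attacks there and the iminium salt 13 is hydrolysed to the aldehyde. The benzyl ether keeps the side-chain oxygen from being formylated or chlorinated.

Step 8
Reactants: 14 2-(3,4-dibenzyloxy-5-methoxyphenyl)-5-(3-benzyloxypropyl)-7-methoxybenzofuran-3-carbaldehyde
Product: 15 Mururin C, 2-(3,4-dihydroxy-5-methoxyphenyl)-5-(3-hydroxypropyl)-7-methoxybenzofuran-3-carbaldehyde
Conditions: BCl3, C6HMe5, CH2Cl2, −78 to −30 °C; then MeOH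
Reagents that add atoms: none
Why: Lewis-acid debenzylation: BCl3 ionises the three O–benzyl bonds at low temperature and pentamethylbenzene traps the benzyl cations by Friedel–Crafts alkylation, so no reducing agent meets the aldehyde or the C2=C3 bond and the electron-rich rings are not re-benzylated. Neither methyl ether is next to a carbonyl group, so both should survive below −30 °C; the boron esters formed are cleaved by the methanol quench.

## Compound list

1 | allyl benzyl ether | C=CCOCc1ccccc1 | starting material
2 | 9-borabicyclo[3.3.1]nonane (9-BBN) | B1C2CCCC1CCC2 | starting material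
3 | 4-bromo-2-methoxyaniline | COc1cc(Br)ccc1N | starting material
4 | 9-(3-benzyloxypropyl)-9-borabicyclo[3.3.1]nonane | C(CCOCc1ccccc1)B1C2CCCC1CCC2 | intermediate (not isolated)
5 | 4-(3-benzyloxypropyl)-2-methoxyaniline | COc1cc(CCCOCc2ccccc2)ccc1N | intermediate
6 | 4-(3-benzyloxypropyl)-2-methoxybenzenediazonium p-toluenesulfonate | COc1cc(CCCOCc2ccccc2)ccc1[N+]#N.Cc1ccc(S(=O)(=O)[O-])cc1 | intermediate (not isolated)
7 | 4-(3-benzyloxypropyl)-1-iodo-2-methoxybenzene | COc1cc(CCCOCc2ccccc2)ccc1I | intermediate
8 | 3,4-dihydroxy-5-methoxybenzaldehyde | COc1cc(C=O)cc(O)c1O | starting material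
9 | 3,4-dibenzyloxy-5-methoxybenzaldehyde | COc1cc(C=O)cc(OCc2ccccc2)c1OCc1ccccc1 | intermediate
10 | rac-2-(3,4-dibenzyloxy-5-methoxyphenyl)oxirane (racemate; the (S)-enantiomer is drawn) | COc1cc([C@H]2CO2)cc(OCc2ccccc2)c1OCc1ccccc1 | intermediate
11 | rac-2-(3,4-dibenzyloxy-5-methoxyphenyl)-5-(3-benzyloxypropyl)-7-methoxy-2,3-dihydrobenzofuran (racemate; the (R)-enantiomer is drawn, same spatial arrangement at C2 as in 10) | COc1cc([C@H]2Cc3cc(CCCOCc4ccccc4)cc(OC)c3O2)cc(OCc2ccccc2)c1OCc1ccccc1 | intermediate
12 | 2-(3,4-dibenzyloxy-5-methoxyphenyl)-5-(3-benzyloxypropyl)-7-methoxybenzofuran | COc1cc(-c2cc3cc(CCCOCc4ccccc4)cc(OC)c3o2)cc(OCc2ccccc2)c1OCc1ccccc1 | intermediate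
13 | N-{[2-(3,4-dibenzyloxy-5-methoxyphenyl)-5-(3-benzyloxypropyl)-7-methoxybenzofuran-3-yl]methylidene}-N-methylmethanaminium chloride | COc1cc(-c2oc3c(OC)cc(CCCOCc4ccccc4)cc3c2C=[N+](C)C)cc(OCc2ccccc2)c1OCc1ccccc1.[Cl-] | intermediate (not isolated)
14 | 2-(3,4-dibenzyloxy-5-methoxyphenyl)-5-(3-benzyloxypropyl)-7-methoxybenzofuran-3-carbaldehyde | COc1cc(-c2oc3c(OC)cc(CCCOCc4ccccc4)cc3c2C=O)cc(OCc2ccccc2)c1OCc1ccccc1 | intermediate
15 | Mururin C, 2-(3,4-dihydroxy-5-methoxyphenyl)-5-(3-hydroxypropyl)-7-methoxybenzofuran-3-carbaldehyde (no stereocentre) | COc1cc(-c2oc3c(OC)cc(CCCO)cc3c2C=O)cc(O)c1O | target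

## Step count and least certain steps

Total: 8 steps. Longest linear sequence: 6 steps (1, 2, 5, 6, 7, 8 or 3, 4, 5, 6, 7, 8).

**Step 5 (key step).** The most likely failure is loss of the epoxide before the palladacycle can use it. An aryl epoxide with a para-alkoxy group isomerises easily to the arylacetaldehyde under Lewis-acidic divalent palladium or after benzylic opening by iodide. A second loss channel is β-hydride elimination of the palladium alkoxide in place of C–O reductive elimination, which would end in a ketone and a reduced arene. The fallback gives up the relay and closes the furan from an ortho-iodophenol and an alkyne. It sets out from 7 and 9 and comes back at 12, so step 6 is not needed on this path.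
- Copper-catalysed hydroxylation of 7 (CuI, 1,10-phenanthroline, KOH, DMSO/H2O, 100 °C) should give 4-(3-benzyloxypropyl)-2-methoxyphenol F1.
- Iodination of F1 with N-iodosuccinimide in MeCN should enter the only free position ortho to the hydroxyl and give 4-(3-benzyloxypropyl)-2-iodo-6-methoxyphenol F2.
- Aldehyde 9 is homologated with the Ohira–Bestmann reagent (dimethyl (1-diazo-2-oxopropyl)phosphonate, K2CO3, MeOH) to 1,2-dibenzyloxy-5-ethynyl-3-methoxybenzene F3.
- Sonogashira coupling of F2 with F3 (Pd(PPh3)2Cl2, CuI, Et3N, DMF, 60 °C), with 5-endo closure of the phenol onto the alkyne in the same flask, should give 12.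

**Step 6.** The most likely failure is oxidation at the wrong benzylic site, namely C1 of the propyl chain para to O1 or a benzyl ether CH2, or over-oxidation of the electron-rich product by excess quinone. The fallback replaces hydride abstraction by an elimination–oxidative cyclisation pair. It sets out from 11 and comes back at 12.
- Lithium diisopropylamide in THF (−78 to 0 °C) should remove a C3 proton and expel the C7a phenoxide (E1cB ring opening) to give 2-[(E)-2-(3,4-dibenzyloxy-5-methoxyphenyl)ethenyl]-4-(3-benzyloxypropyl)-6-methoxyphenol F4.
- Iodine and K2CO3 in THF should then close F4 by iodocyclisation and loss of hydrogen iodide to 12.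

**Step 7.** The most likely failure is loss of site selectivity: attack of the chloroiminium ion on the ring B positions next to the benzofuran or on C4/C6 of ring A, or a second formylation under forcing conditions. The fallback fixes the position with a halogen first. It sets out from 12 and comes back at 14.
- N-Bromosuccinimide in DMF at 0 °C should brominate C3 and give 3-bromo-2-(3,4-dibenzyloxy-5-methoxyphenyl)-5-(3-benzyloxypropyl)-7-methoxybenzofuran F5.
- Bromine–lithium exchange on F5 with n-BuLi in THF at −78 °C and quenching with DMF should give 14.

**Step 8.** The most likely failure is boron-assisted loss of the C5' methyl ether next to the freed catechol if the mixture must be warmed to complete cleavage of the slower alkyl benzyl ether. Incomplete scavenging of benzyl cations could also lead to ring benzylation. The fallback changes the order of events and the protecting groups so that no benzyl ether remains when the aldehyde is present. It sets out from 12 and comes back at 15.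
- Hydrogenolysis of 12 (H2, Pd/C, EtOAc/MeOH) should give 2-(3,4-dihydroxy-5-methoxyphenyl)-5-(3-hydroxypropyl)-7-methoxybenzofuran F6.
- Acetylation of F6 (Ac2O, pyridine) should give 3-[2-(3,4-diacetoxy-5-methoxyphenyl)-7-methoxybenzofuran-5-yl]propyl acetate F7.
- Vilsmeier–Haack formylation of F7 (POCl3, DMF) should give 3-[2-(3,4-diacetoxy-5-methoxyphenyl)-3-formyl-7-methoxybenzofuran-5-yl]propyl acetate F8; the acetylated ring B is deactivated, which also helps the site selectivity.
- Methanolysis of F8 (K2CO3, MeOH, 0 °C, argon) should give 15.

## Further compounds

F1 | step 5 | 4-(3-benzyloxypropyl)-2-methoxyphenol | COc1cc(CCCOCc2ccccc2)ccc1O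
F2 | step 5 | 4-(3-benzyloxypropyl)-2-iodo-6-methoxyphenol | COc1cc(CCCOCc2ccccc2)cc(I)c1O
F3 | step 5 | 1,2-dibenzyloxy-5-ethynyl-3-methoxybenzene | COc1cc(C#C)cc(OCc2ccccc2)c1OCc1ccccc1
F4 | step 6 | 2-[(E)-2-(3,4-dibenzyloxy-5-methoxyphenyl)ethenyl]-4-(3-benzyloxypropyl)-6-methoxyphenol | COc1cc(/C=C/c2cc(CCCOCc3ccccc3)cc(OC)c2O)cc(OCc2ccccc2)c1OCc1ccccc1
F5 | step 7 | 3-bromo-2-(3,4-dibenzyloxy-5-methoxyphenyl)-5-(3-benzyloxypropyl)-7-methoxybenzofuran | COc1cc(-c2oc3c(OC)cc(CCCOCc4ccccc4)cc3c2Br)cc(OCc2ccccc2)c1OCc1ccccc1
F6 | step 8 | 2-(3,4-dihydroxy-5-methoxyphenyl)-5-(3-hydroxypropyl)-7-methoxybenzofuran | COc1cc(-c2cc3cc(CCCO)cc(OC)c3o2)cc(O)c1O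
F7 | step 8 | 3-[2-(3,4-diacetoxy-5-methoxyphenyl)-7-methoxybenzofuran-5-yl]propyl acetate | COc1cc(-c2cc3cc(CCCOC(C)=O)cc(OC)c3o2)cc(OC(C)=O)c1OC(C)=O
F8 | step 8 | 3-[2-(3,4-diacetoxy-5-methoxyphenyl)-3-formyl-7-methoxybenzofuran-5-yl]propyl acetate | COc1cc(-c2oc3c(OC)cc(CCCOC(C)=O)cc3c2C=O)cc(OC(C)=O)c1OC(C)=O
A1 | alternative 1 | ethyl 4-(2-diazoacetyl)-2-(3,4-dibenzyloxy-5-methoxyphenyl)furan-3-carboxylate | CCOC(=O)c1c(-c2cc(OC)c(OCc3ccccc3)c(OCc3ccccc3)c2)occ1C(=O)C=[N+]=[N-]
A2 | alternative 1 | (triisopropylsiloxy)acetylene | C#CO[Si](C(C)C)(C(C)C)C(C)C
A3 | alternative 1 | ethyl 2-(3,4-dibenzyloxy-5-methoxyphenyl)-7-hydroxy-5-(triisopropylsilyloxy)benzofuran-3-carboxylate | CCOC(=O)c1c(-c2cc(OC)c(OCc3ccccc3)c(OCc3ccccc3)c2)oc2c(O)cc(O[Si](C(C)C)(C(C)C)C(C)C)cc12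
A4 | alternative 2 | methyl 3,3-dibromo-2-[2-hydroxy-3-methoxy-5-(3-(tert-butyldimethylsilyloxy)propyl)phenyl]acrylate | COC(=O)C(=C(Br)Br)c1cc(CCCO[Si](C)(C)C(C)(C)C)cc(OC)c1O
A5 | alternative 2 | 2-(3,4-dibenzyloxy-5-methoxyphenyl)-4,4,5,5-tetramethyl-1,3,2-dioxaborolane | COc1cc(B2OC(C)(C)C(C)(C)O2)cc(OCc2ccccc2)c1OCc1ccccc1
A6 | alternative 2 | methyl 2-(3,4-dibenzyloxy-5-methoxyphenyl)-7-methoxy-5-(3-(tert-butyldimethylsilyloxy)propyl)benzofuran-3-carboxylate | COC(=O)c1c(-c2cc(OC)c(OCc3ccccc3)c(OCc3ccccc3)c2)oc2c(OC)cc(CCCO[Si](C)(C)C(C)(C)C)cc12
A7 | alternative 3 | (5-allyl-2-hydroxy-3-methoxyphenyl)(3,4-dibenzyloxy-5-methoxyphenyl)methanone | COc1cc(C(=O)c2cc(CC=C)cc(OC)c2O)cc(OCc2ccccc2)c1OCc1ccccc1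
A8 | alternative 3 | ethyl diazoacetate | CCOC(=O)C=[N+]=[N-]
A9 | alternative 3 | ethyl 5-allyl-2-(3,4-dibenzyloxy-5-methoxyphenyl)-7-methoxybenzofuran-3-carboxylate | CCOC(=O)c1c(-c2cc(OC)c(OCc3ccccc3)c(OCc3ccccc3)c2)oc2c(OC)cc(CC=C)cc12
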